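**Retrosynthetic overview**
1. Target ⇐ tri-O-methyl ether 28 (thiolate demethylation) ⇐ two directed ortho-metalation/acylation events on carbinol 22, which carries the arene as a 2,4,6-trimethoxybenzyl group on the quaternary ring carbon.
2. Seven-membered ring (closed last) ⇐ Cope rearrangement of the all-cis cyclopropane 18, which bears a cyclopentenyl group, an (E)-propenyl group and a CO2Me group; afterwards only diimide reduction of the extra cis-alkene and methyl addition to the ester remain.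
3. Enabling feature: in the seven-membered ring the trisubstituted alkene (ring-fusion C=CH), the neighbouring CH that carries C(CH3)2OH, the CH2–CH2 pair and the CH(CH3)–CH(ring fusion) bond form a masked cyclohepta-1,4-diene. The CH(CMe2OH) carbon can therefore come from a cyclopropane carbon and the CH(CH3)–CH bond from the union of two alkene termini.
4. Cyclopropane 18 (a ring absent from the target) ⇐ lactone 14 by enantioselective intramolecular cyclopropanation of the (Z)-allylic diazoacetate 13; the temporary lactone tether fixes the all-cis geometry and is then opened into the ester and (E)-propenyl arms.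
5. Cyclopentane with the quaternary stereocentre ⇐ dione 3 (CBS desymmetrisation, deoxygenation, enol triflate, Sonogashira coupling). Ring order: benzene ring and cyclopentane are bought, lactone and cyclopropane are temporary rings (step 10), the seven-membered ring closes last (step 14).

Key step: step 14

Remark: TMB = (2,4,6-trimethoxyphenyl)methyl; the sense of induction of the CBS catalyst and of Rh2(5R-MEPY)4 is assumed to follow the parent ketones and simple (Z)-allylic diazoacetates, and the other catalyst enantiomer would be used if it does not.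

Step 1
Reactants: 1 (2,4,6-trimethoxyphenyl)methanol; 2 2-methylcyclopentane-1,3-dione
Product: 3 2-methyl-2-TMB-cyclopentane-1,3-dione
Conditions: TsOH·H2O (5 mol%), MeNO2, 50 °C, 2 in excess
Reagents that add atoms: none
Why: Acid-catalysed SN1 C-benzylation of a 1,3-dicarbonyl compound by a benzylic alcohol: the 2,4,6-trimethoxybenzyl cation forms readily and the enol of 2 captures it at carbon (O-alkylation is reversible under these conditions), and no stereocentre is formed.

Step 2
Reactants: 3 2-methyl-2-TMB-cyclopentane-1,3-dione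
Product: 4 (2S,3S)-3-hydroxy-2-methyl-2-TMB-cyclopentan-1-one (OH cis to TMB)
Conditions: (R)-2-methyl-CBS-oxazaborolidine (20 mol%), BH3·THF (0.6 equiv), THF, −30 °C; MeOH, then H2O
Reagents that add atoms: none
Why: Corey–Bakshi–Shibata reduction used as a desymmetrisation: the catalyst fixes the configuration of the new carbinol carbon (quaternary carbon as the large group) and hydride enters anti to the TMB group, so the two together decide which enantiotopic carbonyl is reduced and thereby the quaternary stereocentre, and the minor diastereomer (opposite quaternary configuration) should be removable by chromatography.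

Step 3
Reactants: 4 (2S,3S)-3-hydroxy-2-methyl-2-TMB-cyclopentan-1-one
Product: 5 O-[(1S,2S)-2-methyl-3-oxo-2-TMB-cyclopentyl] 1H-imidazole-1-carbothioate
Conditions: 1,1'-thiocarbonyldiimidazole, DMAP (cat.), ClCH2CH2Cl, 70 °C
Reagents that add atoms: 1,1'-thiocarbonyldiimidazole, S=C(n1ccnc1)n1ccnc1
Why: Thioacylation of the secondary alcohol (first half of a Barton–McCombie deoxygenation) under nearly neutral conditions that avoid retro-aldol opening of the β-hydroxy ketone, with both stereocentres untouched.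

Step 4
Reactants: 5 O-[(1S,2S)-2-methyl-3-oxo-2-TMB-cyclopentyl] 1H-imidazole-1-carbothioate
Product: 6 (2R)-2-methyl-2-TMB-cyclopentan-1-one
Conditions: Bu3SnH, AIBN (cat.), toluene, 110 °C
Reagents that add atoms: none
Why: Barton–McCombie radical deoxygenation removes the carbinol carbon's oxygen and leaves the non-epimerisable quaternary carbon as the only stereocentre.

Step 5
Reactants: 6 (2R)-2-methyl-2-TMB-cyclopentan-1-one
Product: 8 (5R)-5-methyl-5-TMB-cyclopent-1-en-1-yl trifluoromethanesulfonate, via potassium enolate 7 (not isolated)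
Conditions: KHMDS, THF, −78 °C; then PhNTf2, −78 → 0 °C
Reagents that add atoms: N-phenylbis(trifluoromethanesulfonimide), O=S(=O)(N(c1ccccc1)S(=O)(=O)C(F)(F)F)C(F)(F)F
Why: Enolate triflation: enolisation can occur only on the CH2 side because the other α-carbon is quaternary, and O-sulfonylation gives a single enol triflate.

Step 6
Reactants: 8 (5R)-5-methyl-5-TMB-cyclopent-1-en-1-yl trifluoromethanesulfonate; 9 prop-2-yn-1-ol
Product: 10 3-[(5R)-5-methyl-5-TMB-cyclopent-1-en-1-yl]prop-2-yn-1-ol
Conditions: Pd(PPh3)4 (5 mol%), CuI (10 mol%), Et3N, DMF, 40 °C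
Reagents that add atoms: none
Why: Sonogashira coupling of an alkenyl triflate with a terminal alkyne, whose small sp nucleophile should couple even next to the quaternary carbon.

Step 7
Reactants: 10 3-[(5R)-5-methyl-5-TMB-cyclopent-1-en-1-yl]prop-2-yn-1-ol
Product: 11 (2Z)-3-[(5R)-5-methyl-5-TMB-cyclopent-1-en-1-yl]prop-2-en-1-ol
Conditions: H2 (1 atm), Pd/CaCO3 poisoned with Pb(OAc)2, quinoline, EtOAc, rt
Reagents that add atoms: none
Why: Partial syn-hydrogenation of the alkyne over poisoned palladium gives the (Z)-alkene that the all-cis cyclopropane requires, while the trisubstituted ring alkene should not be reduced.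

Step 8
Reactants: 11 (2Z)-3-[(5R)-5-methyl-5-TMB-cyclopent-1-en-1-yl]prop-2-en-1-ol
Product: 12 (2Z)-3-[(5R)-5-methyl-5-TMB-cyclopent-1-en-1-yl]prop-2-en-1-yl 2-bromoacetate
Conditions: BrCH2COBr, NaHCO3, MeCN, 0 °C
Reagents that add atoms: bromoacetyl bromide, BrCC(Br)=O
Why: Esterification of the primary allylic alcohol with an acid bromide under weak-base buffering.

Step 9
Reactants: 12 (2Z)-3-[(5R)-5-methyl-5-TMB-cyclopent-1-en-1-yl]prop-2-en-1-yl 2-bromoacetate
Product: 13 (2Z)-3-[(5R)-5-methyl-5-TMB-cyclopent-1-en-1-yl]prop-2-en-1-yl 2-diazoacetate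
Conditions: TsNHNHTs, DBU, THF, 0 °C
Reagents that add atoms: N,N'-ditosylhydrazine, Cc1ccc(cc1)S(=O)(=O)NNS(=O)(=O)c1ccc(C)cc1
Why: Bromoacetate-to-diazoacetate conversion by N-alkylation of the ditosylhydrazine and double elimination of sulfinate with DBU.

Step 10
Reactants: 13 (2Z)-3-[(5R)-5-methyl-5-TMB-cyclopent-1-en-1-yl]prop-2-en-1-yl 2-diazoacetate
Product: 14 (1S,5R,6S)-6-[(5R)-5-methyl-5-TMB-cyclopent-1-en-1-yl]-3-oxabicyclo[3.1.0]hexan-2-one
Conditions: Rh2(5R-MEPY)4 (dirhodium tetrakis[methyl (5R)-2-oxopyrrolidine-5-carboxylate], 1 mol%), CH2Cl2, 40 °C, slow addition of 13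
Reagents that add atoms: none
Why: Intramolecular cyclopropanation of an allylic diazoacetate by a chiral divalent rhodium carboxamidate carbenoid: the five-membered lactone tether forces the carbonyl carbon cis to the CH2O arm, the (Z)-alkene geometry is retained so the cyclopentenyl group is cis as well (all-cis), and the catalyst rather than the remote quaternary centre should select the alkene face and so the absolute configuration of the three new stereocentres.

Step 11
Reactants: 14 (1S,5R,6S)-6-[(5R)-5-methyl-5-TMB-cyclopent-1-en-1-yl]-3-oxabicyclo[3.1.0]hexan-2-one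
Product: 16 methyl (1S,2R,3S)-2-(hydroxymethyl)-3-[(5R)-5-methyl-5-TMB-cyclopent-1-en-1-yl]cyclopropane-1-carboxylate, via potassium carboxylate 15 (not isolated)
Conditions: KOH (1.0 equiv), THF/H2O, rt; evaporate; MeI, DMF, 0 °C
Reagents that add atoms: potassium hydroxide, [K+].[OH-]; iodomethane, CI
Why: Saponification of the lactone followed by SN2 O-methylation of the carboxylate opens the temporary tether under basic conditions that never expose the cis hydroxy acid to acid (where it would relactonise), and none of the cyclopropane stereocentres is enolised.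

Step 12
Reactants: 16 methyl (1S,2R,3S)-2-(hydroxymethyl)-3-[(5R)-5-methyl-5-TMB-cyclopent-1-en-1-yl]cyclopropane-1-carboxylate
Product: 17 methyl (1S,2R,3S)-2-formyl-3-[(5R)-5-methyl-5-TMB-cyclopent-1-en-1-yl]cyclopropane-1-carboxylate
Conditions: Dess–Martin periodinane, pyridine, CH2Cl2, 0 °C; crude 16 used directly, 17 used at once
Reagents that add atoms: none
Why: Dess–Martin oxidation of the primary alcohol under buffered, non-epimerising conditions, with the aldehyde carried on immediately because a cis-alkenyl cyclopropanecarbaldehyde can slowly equilibrate with a dihydrooxepine.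

Step 13
Reactants: 17 methyl (1S,2R,3S)-2-formyl-3-[(5R)-5-methyl-5-TMB-cyclopent-1-en-1-yl]cyclopropane-1-carboxylate
Product: 18 methyl (1R,2R,3S)-2-[(1E)-prop-1-en-1-yl]-3-[(5R)-5-methyl-5-TMB-cyclopent-1-en-1-yl]cyclopropane-1-carboxylate
Conditions: CH3CHI2, CrCl2, THF, 0 °C → rt; product kept cold
Reagents that add atoms: 1,1-diiodoethane, CC(I)I
Why: Takai–Utimoto olefination: the geminal dichromium reagent adds only to the aldehyde (the ester is inert), is too weakly basic to epimerise the cyclopropane, and should give the (E)-propenyl group whose geometry later fixes the methyl-bearing stereocentre.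

Step 14
Reactants: 18 methyl (1R,2R,3S)-2-[(1E)-prop-1-en-1-yl]-3-[(5R)-5-methyl-5-TMB-cyclopent-1-en-1-yl]cyclopropane-1-carboxylate
Product: 19 methyl (1R,3aR,4R,7R)-1,4-dimethyl-1-TMB-1,2,3,3a,4,7-hexahydroazulene-7-carboxylate
Conditions: toluene (degassed, dilute), BHT (cat.), sealed tube, 110–130 °C
Reagents that add atoms: none
Why: On heating, the two cis alkenyl groups fold over the three-membered ring (endo,endo boat) and a concerted [3,3]-sigmatropic shift, driven by release of cyclopropane strain, breaks the bond between the two alkenyl-bearing ring carbons and joins the cyclopentene CH to the propenyl CH(CH3) terminus. The closest known reaction type is the thermal cis-divinylcyclopropane to cyclohepta-1,4-diene (Cope) rearrangement, including substrates with a cyclopentenyl terminus and a cis substituent on the third ring carbon, which need heating but remain stereospecific. The seven-membered ring is closed by this suprafacial [3,3] ring expansion (the three ring carbons plus the four alkene carbons), which leaves the ring-fusion C=CH alkene in place and a second cis-alkene where the CH2–CH2 pair will be. The ring-fusion CH stereocentre is set by the fixed cyclopentene geometry (ring CH2 outside, H inside the boat) and the CH(CH3) stereocentre by the E geometry of the propenyl group, so the two hydrogens end cis. The ester-bearing carbon keeps its configuration and, being cis to both alkenyl groups in 18, ends cis to those two hydrogens, as the target requires. The step needs the concerted boat pathway to outrun one-centre epimerisation of the cyclopropane: both inward positions on the termini are hydrogens, the planar ester can turn its edge toward the forming bond, the quaternary carbon on the inner cyclopentene carbon favours the reactive rotamer, and no C–H bond cis to the alkenes is available for a homodienyl hydrogen shift.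

Step 15
Reactants: 19 methyl (1R,3aR,4R,7R)-1,4-dimethyl-1-TMB-1,2,3,3a,4,7-hexahydroazulene-7-carboxylate
Product: 20 methyl (1R,3aR,4R,7R)-1,4-dimethyl-1-TMB-1,2,3,3a,4,5,6,7-octahydroazulene-7-carboxylate
Conditions: 2-nitrobenzenesulfonohydrazide, Et3N, CH2Cl2, rt
Reagents that add atoms: none
Why: Diimide reduction (concerted syn transfer of H2) discriminates by substitution, so the cis-disubstituted ring alkene should be reduced while the trisubstituted alkene flanked by the quaternary carbon is left, and no stereocentre is created.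

Step 16
Reactants: 20 methyl (1R,3aR,4R,7R)-1,4-dimethyl-1-TMB-1,2,3,3a,4,5,6,7-octahydroazulene-7-carboxylate
Product: 22 2-[(1R,3aR,4R,7R)-1,4-dimethyl-1-TMB-1,2,3,3a,4,5,6,7-octahydroazulen-7-yl]propan-2-ol, via methyl ketone 21 (not isolated)
Conditions: MeLi, CeCl3 (anhydrous), THF, −78 → 0 °C
Reagents that add atoms: methyllithium, [Li]C
Why: Double 1,2-addition of an organocerium reagent to the ester, where the weakly basic cerium reagent avoids enolisation of the allylic α-CH so that the stereocentre next to the new carbinol is kept.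

Step 17
Reactants: 22 2-[(1R,3aR,4R,7R)-1,4-dimethyl-1-TMB-1,2,3,3a,4,5,6,7-octahydroazulen-7-yl]propan-2-ol; 23 3-methylbutanal
Product: 25 1-[3-[[(1R,3aR,4R,7R)-7-(2-hydroxypropan-2-yl)-1,4-dimethyl-1,2,3,3a,4,5,6,7-octahydroazulen-1-yl]methyl]-2,4,6-trimethoxyphenyl]-3-methylbutan-1-ol (both carbinol epimers), via dilithio species 24 (not isolated)
Conditions: n-BuLi (2.2 equiv), TMEDA, THF, 0 °C; then 23, −78 °C; H2O
Reagents that add atoms: none
Why: Directed ortho-metalation: after deprotonation of the tertiary alcohol, n-BuLi/TMEDA lithiates an aryl C–H flanked by two methoxy groups (the two such positions are equivalent) and the aryllithium adds to the aldehyde, the new carbinol centre being formed without control and removed in step 19.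

Step 18
Reactants: 25 1-[3-[[(1R,3aR,4R,7R)-7-(2-hydroxypropan-2-yl)-1,4-dimethyl-1,2,3,3a,4,5,6,7-octahydroazulen-1-yl]methyl]-2,4,6-trimethoxyphenyl]-3-methylbutan-1-ol
Product: 27 3-[[(1R,3aR,4R,7R)-7-(2-hydroxypropan-2-yl)-1,4-dimethyl-1,2,3,3a,4,5,6,7-octahydroazulen-1-yl]methyl]-5-(1-hydroxy-3-methylbutyl)-2,4,6-trimethoxybenzaldehyde, via trilithio species 26 (not isolated)
Conditions: n-BuLi (3.3 equiv), TMEDA, THF, 0 °C; then DMF, −78 → 0 °C; H2O
Reagents that add atoms: N,N-dimethylformamide, CN(C)C=O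
Why: Second directed ortho-metalation at the only remaining aryl C–H, again between two methoxy groups, followed by formylation of the aryllithium with DMF.

Step 19
Reactants: 27 3-[[(1R,3aR,4R,7R)-7-(2-hydroxypropan-2-yl)-1,4-dimethyl-1,2,3,3a,4,5,6,7-octahydroazulen-1-yl]methyl]-5-(1-hydroxy-3-methylbutyl)-2,4,6-trimethoxybenzaldehyde
Product: 28 3-[[(1R,3aR,4R,7R)-7-(2-hydroxypropan-2-yl)-1,4-dimethyl-1,2,3,3a,4,5,6,7-octahydroazulen-1-yl]methyl]-2,4,6-trimethoxy-5-(3-methylbutanoyl)benzaldehyde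
Conditions: Dess–Martin periodinane, pyridine, CH2Cl2, 0 °C → rt
Reagents that add atoms: none
Why: Dess–Martin oxidation converts the secondary benzylic alcohol into the isovaleryl ketone, while the tertiary alcohol cannot be oxidised and the aryl aldehyde is not affected.

Step 20
Reactants: 28 3-[[(1R,3aR,4R,7R)-7-(2-hydroxypropan-2-yl)-1,4-dimethyl-1,2,3,3a,4,5,6,7-octahydroazulen-1-yl]methyl]-2,4,6-trimethoxy-5-(3-methylbutanoyl)benzaldehyde
Product: 29 2,4,6-trihydroxy-3-[[(1R,3aR,4R,7R)-7-(2-hydroxypropan-2-yl)-1,4-dimethyl-1,2,3,3a,4,5,6,7-octahydroazulen-1-yl]methyl]-5-(3-methylbutanoyl)benzaldehyde (CNP0583424.1)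
Conditions: EtSNa (excess), DMF, 120 °C; then cold dilute HCl
Reagents that add atoms: none
Why: Nucleophilic (SN2) O-demethylation by thiolate: every methoxy group is ortho to a carbonyl group, which makes each phenoxide a good leaving group, and the basic medium spares the tertiary alcohol and the trisubstituted alkene that acid would engage.

**Compound list**
1 | (2,4,6-trimethoxyphenyl)methanol | COc1cc(OC)c(CO)c(OC)c1 | starting material
2 | 2-methylcyclopentane-1,3-dione | CC1C(=O)CCC1=O | starting material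
3 | 2-methyl-2-[(2,4,6-trimethoxyphenyl)methyl]cyclopentane-1,3-dione | COc1cc(OC)c(CC2(C)C(=O)CCC2=O)c(OC)c1 | intermediate
4 | (2S,3S)-3-hydroxy-2-methyl-2-[(2,4,6-trimethoxyphenyl)methyl]cyclopentan-1-one | O=C1CC[C@H](O)[C@]1(C)Cc1c(OC)cc(OC)cc1OC | intermediate
5 | O-[(1S,2S)-2-methyl-3-oxo-2-[(2,4,6-trimethoxyphenyl)methyl]cyclopentyl] 1H-imidazole-1-carbothioate | O=C1CC[C@H](OC(=S)n2ccnc2)[C@]1(C)Cc1c(OC)cc(OC)cc1OC | intermediate
6 | (2R)-2-methyl-2-[(2,4,6-trimethoxyphenyl)methyl]cyclopentan-1-one | O=C1CCC[C@]1(C)Cc1c(OC)cc(OC)cc1OC | intermediate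
7 | potassium (5R)-5-methyl-5-[(2,4,6-trimethoxyphenyl)methyl]cyclopent-1-en-1-olate | [K+].[O-]C1=CCC[C@]1(C)Cc1c(OC)cc(OC)cc1OC | intermediate (not isolated)
8 | (5R)-5-methyl-5-[(2,4,6-trimethoxyphenyl)methyl]cyclopent-1-en-1-yl trifluoromethanesulfonate | O=S(=O)(OC1=CCC[C@]1(C)Cc1c(OC)cc(OC)cc1OC)C(F)(F)F | intermediate
9 | prop-2-yn-1-ol | C#CCO | starting material
10 | 3-[(5R)-5-methyl-5-[(2,4,6-trimethoxyphenyl)methyl]cyclopent-1-en-1-yl]prop-2-yn-1-ol | OCC#CC1=CCC[C@]1(C)Cc1c(OC)cc(OC)cc1OC | intermediate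
11 | (2Z)-3-[(5R)-5-methyl-5-[(2,4,6-trimethoxyphenyl)methyl]cyclopent-1-en-1-yl]prop-2-en-1-ol | OC/C=C\C1=CCC[C@]1(C)Cc1c(OC)cc(OC)cc1OC | intermediate
12 | (2Z)-3-[(5R)-5-methyl-5-[(2,4,6-trimethoxyphenyl)methyl]cyclopent-1-en-1-yl]prop-2-en-1-yl 2-bromoacetate | BrCC(=O)OC/C=C\C1=CCC[C@]1(C)Cc1c(OC)cc(OC)cc1OC | intermediate
13 | (2Z)-3-[(5R)-5-methyl-5-[(2,4,6-trimethoxyphenyl)methyl]cyclopent-1-en-1-yl]prop-2-en-1-yl 2-diazoacetate | [N-]=[N+]=CC(=O)OC/C=C\C1=CCC[C@]1(C)Cc1c(OC)cc(OC)cc1OC | intermediate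
14 | (1S,5R,6S)-6-[(5R)-5-methyl-5-[(2,4,6-trimethoxyphenyl)methyl]cyclopent-1-en-1-yl]-3-oxabicyclo[3.1.0]hexan-2-one | O=C1OC[C@@H]2[C@H](C3=CCC[C@]3(C)Cc3c(OC)cc(OC)cc3OC)[C@H]12 | intermediate
15 | potassium (1S,2R,3S)-2-(hydroxymethyl)-3-[(5R)-5-methyl-5-[(2,4,6-trimethoxyphenyl)methyl]cyclopent-1-en-1-yl]cyclopropane-1-carboxylate | [K+].[O-]C(=O)[C@@H]1[C@H](CO)[C@@H]1C1=CCC[C@]1(C)Cc1c(OC)cc(OC)cc1OC | intermediate (not isolated)
16 | methyl (1S,2R,3S)-2-(hydroxymethyl)-3-[(5R)-5-methyl-5-[(2,4,6-trimethoxyphenyl)methyl]cyclopent-1-en-1-yl]cyclopropane-1-carboxylate | COC(=O)[C@@H]1[C@H](CO)[C@@H]1C1=CCC[C@]1(C)Cc1c(OC)cc(OC)cc1OC | intermediate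
17 | methyl (1S,2R,3S)-2-formyl-3-[(5R)-5-methyl-5-[(2,4,6-trimethoxyphenyl)methyl]cyclopent-1-en-1-yl]cyclopropane-1-carboxylate | COC(=O)[C@@H]1[C@H](C=O)[C@@H]1C1=CCC[C@]1(C)Cc1c(OC)cc(OC)cc1OC | intermediate
18 | methyl (1R,2R,3S)-2-[(1E)-prop-1-en-1-yl]-3-[(5R)-5-methyl-5-[(2,4,6-trimethoxyphenyl)methyl]cyclopent-1-en-1-yl]cyclopropane-1-carboxylate | COC(=O)[C@@H]1[C@H](/C=C/C)[C@@H]1C1=CCC[C@]1(C)Cc1c(OC)cc(OC)cc1OC | intermediate
19 | methyl (1R,3aR,4R,7R)-1,4-dimethyl-1-[(2,4,6-trimethoxyphenyl)methyl]-1,2,3,3a,4,7-hexahydroazulene-7-carboxylate | COc1cc(OC)c(C[C@@]2(C)CC[C@H]3C2=C[C@H](C(=O)OC)C=C[C@H]3C)c(OC)c1 | intermediate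
20 | methyl (1R,3aR,4R,7R)-1,4-dimethyl-1-[(2,4,6-trimethoxyphenyl)methyl]-1,2,3,3a,4,5,6,7-octahydroazulene-7-carboxylate | COc1cc(OC)c(C[C@@]2(C)CC[C@H]3C2=C[C@H](C(=O)OC)CC[C@H]3C)c(OC)c1 | intermediate
21 | 1-[(1R,3aR,4R,7R)-1,4-dimethyl-1-[(2,4,6-trimethoxyphenyl)methyl]-1,2,3,3a,4,5,6,7-octahydroazulen-7-yl]ethan-1-one | COc1cc(OC)c(C[C@@]2(C)CC[C@H]3C2=C[C@H](C(C)=O)CC[C@H]3C)c(OC)c1 | intermediate (not isolated)
22 | 2-[(1R,3aR,4R,7R)-1,4-dimethyl-1-[(2,4,6-trimethoxyphenyl)methyl]-1,2,3,3a,4,5,6,7-octahydroazulen-7-yl]propan-2-ol | COc1cc(OC)c(C[C@@]2(C)CC[C@H]3C2=C[C@H](C(C)(C)O)CC[C@H]3C)c(OC)c1 | intermediate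
23 | 3-methylbutanal | CC(C)CC=O | starting material
24 | dilithio species of 22 (lithium alkoxide; aryl carbon between two methoxy groups lithiated) | COc1cc(OC)c(C[C@@]2(C)CC[C@H]3C2=C[C@H](C(C)(C)O[Li])CC[C@H]3C)c(OC)c1[Li] | intermediate (not isolated)
25 | 1-[3-[[(1R,3aR,4R,7R)-7-(2-hydroxypropan-2-yl)-1,4-dimethyl-1,2,3,3a,4,5,6,7-octahydroazulen-1-yl]methyl]-2,4,6-trimethoxyphenyl]-3-methylbutan-1-ol (both carbinol epimers) | CC(C)CC(O)c1c(OC)cc(OC)c(C[C@@]2(C)CC[C@H]3C2=C[C@H](C(C)(C)O)CC[C@H]3C)c1OC | intermediate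
26 | trilithio species of 25 (two lithium alkoxides; remaining aryl carbon lithiated) | CC(C)CC(O[Li])c1c(OC)c([Li])c(OC)c(C[C@@]2(C)CC[C@H]3C2=C[C@H](C(C)(C)O[Li])CC[C@H]3C)c1OC | intermediate (not isolated)
27 | 3-[[(1R,3aR,4R,7R)-7-(2-hydroxypropan-2-yl)-1,4-dimethyl-1,2,3,3a,4,5,6,7-octahydroazulen-1-yl]methyl]-5-(1-hydroxy-3-methylbutyl)-2,4,6-trimethoxybenzaldehyde (both carbinol epimers) | CC(C)CC(O)c1c(OC)c(C=O)c(OC)c(C[C@@]2(C)CC[C@H]3C2=C[C@H](C(C)(C)O)CC[C@H]3C)c1OC | intermediate
28 | 3-[[(1R,3aR,4R,7R)-7-(2-hydroxypropan-2-yl)-1,4-dimethyl-1,2,3,3a,4,5,6,7-octahydroazulen-1-yl]methyl]-2,4,6-trimethoxy-5-(3-methylbutanoyl)benzaldehyde | CC(C)CC(=O)c1c(OC)c(C=O)c(OC)c(C[C@@]2(C)CC[C@H]3C2=C[C@H](C(C)(C)O)CC[C@H]3C)c1OC | intermediate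
29 | 2,4,6-trihydroxy-3-[[(1R,3aR,4R,7R)-7-(2-hydroxypropan-2-yl)-1,4-dimethyl-1,2,3,3a,4,5,6,7-octahydroazulen-1-yl]methyl]-5-(3-methylbutanoyl)benzaldehyde | CC(C)CC(=O)c1c(O)c(C=O)c(O)c(C[C@@]2(C)CC[C@H]3C2=C[C@H](C(C)(C)O)CC[C@H]3C)c1O | target

**Step count and risks**
Total step count: 20. Longest linear sequence: 20 steps (from 1 and 2; 9 and 23 enter as one-step partners).

Steps most likely to fail:

1. Step 14 (Cope rearrangement). The cis ester on the third cyclopropane carbon may slow the boat transition state so far that homolytic one-centre epimerisation of the cyclopropane competes at the temperature needed, which would erode the stereospecific transfer to the three ring stereocentres. Fallback, from 13 back to 20, with the cis group reduced to CH2OH: cyclisation of 13 with the enantiomeric catalyst Rh2(5S-MEPY)4 should give the lactone with the mirror-image bicyclic core F1, in which the two one-carbon arms exchange roles. Reduction with i-Bu2AlH at −78 °C gives the lactol F2. Julia–Kocienski olefination with 5-(ethylsulfonyl)-1-phenyl-1H-tetrazole and KHMDS gives the all-cis (E)-propenyl cyclopropylmethanol F3. The thermal Cope rearrangement of F3 gives the cycloheptadienylmethanol F4, diimide reduction the cycloheptenylmethanol F5, oxidation with TEMPO/PhI(OAc)2 in MeCN–H2O the carboxylic acid F6, and MeI/K2CO3 returns to 20.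

2. Step 10 (intramolecular cyclopropanation). The carbenoid may be intercepted by the electron-rich cyclopentene or arene, or the nearby quaternary centre may oppose the catalyst (mismatched double diastereoselection) and lower the facial selectivity. Fallback, from 9 and 8 back to 14, in which the carbenoid step is run on a simple substrate and the cyclopentenyl group is attached afterwards: 9 is converted with NaAlH2(OCH2CH2OMe)2 and then I2 into (2Z)-3-iodoprop-2-en-1-ol F7. Esterification with BrCH2COBr gives the bromoacetate F8, and TsNHNHTs/DBU the diazoacetate F9. Rh2(5R-MEPY)4 should cyclise F9 to the endo-iodo lactone F10. Triflate 8 is converted by Miyaura borylation (B2pin2, PdCl2(dppf), KOAc) into the alkenyl boronate F11. Suzuki–Miyaura coupling of F10 with F11 (Pd(OAc)2, SPhos, K3PO4, toluene/H2O), which proceeds with retention at the cyclopropyl carbon, gives 14.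

3. Step 13 (olefination of the cis-alkenyl cyclopropanecarbaldehyde). Aldehyde 17 may drift into a dihydrooxepine by retro-Claisen rearrangement or epimerise at its α-carbon before the chromium reagent captures it, and the E selectivity may be incomplete. Fallback, from 16 back to 18, which reverses the polarity so that no cyclopropanecarbaldehyde is ever formed: Mitsunobu thioetherification of 16 with 1-phenyl-1H-tetrazole-5-thiol (PPh3, DIAD) gives the sulfide F12. Oxidation with (NH4)6Mo7O24/H2O2 gives the sulfone F13. Julia–Kocienski olefination of F13 with acetaldehyde (KHMDS, DME, −60 °C) should install the (E)-propenyl group and give 18.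

**Further compounds**
F1 | step 14 | (1R,5S,6R)-6-[(5R)-5-methyl-5-[(2,4,6-trimethoxyphenyl)methyl]cyclopent-1-en-1-yl]-3-oxabicyclo[3.1.0]hexan-2-one | O=C1OC[C@H]2[C@@H](C3=CCC[C@]3(C)Cc3c(OC)cc(OC)cc3OC)[C@@H]12
F2 | step 14 | (1R,5S,6R)-6-[(5R)-5-methyl-5-[(2,4,6-trimethoxyphenyl)methyl]cyclopent-1-en-1-yl]-3-oxabicyclo[3.1.0]hexan-2-ol (both anomers) | OC1OC[C@H]2[C@@H](C3=CCC[C@]3(C)Cc3c(OC)cc(OC)cc3OC)[C@@H]12
F3 | step 14 | [(1R,2S,3R)-2-[(5R)-5-methyl-5-[(2,4,6-trimethoxyphenyl)methyl]cyclopent-1-en-1-yl]-3-[(1E)-prop-1-en-1-yl]cyclopropyl]methanol | OC[C@H]1[C@@H](C2=CCC[C@]2(C)Cc2c(OC)cc(OC)cc2OC)[C@H]1/C=C/C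
F4 | step 14 | [(1R,3aR,4R,7R)-1,4-dimethyl-1-[(2,4,6-trimethoxyphenyl)methyl]-1,2,3,3a,4,7-hexahydroazulen-7-yl]methanol | COc1cc(OC)c(C[C@@]2(C)CC[C@H]3C2=C[C@H](CO)C=C[C@H]3C)c(OC)c1
F5 | step 14 | [(1R,3aR,4R,7R)-1,4-dimethyl-1-[(2,4,6-trimethoxyphenyl)methyl]-1,2,3,3a,4,5,6,7-octahydroazulen-7-yl]methanol | COc1cc(OC)c(C[C@@]2(C)CC[C@H]3C2=C[C@H](CO)CC[C@H]3C)c(OC)c1
F6 | step 14 | (1R,3aR,4R,7R)-1,4-dimethyl-1-[(2,4,6-trimethoxyphenyl)methyl]-1,2,3,3a,4,5,6,7-octahydroazulene-7-carboxylic acid | COc1cc(OC)c(C[C@@]2(C)CC[C@H]3C2=C[C@H](C(=O)O)CC[C@H]3C)c(OC)c1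
F7 | step 10 | (2Z)-3-iodoprop-2-en-1-ol | OC/C=C\I
F8 | step 10 | (2Z)-3-iodoprop-2-en-1-yl 2-bromoacetate | BrCC(=O)OC/C=C\I
F9 | step 10 | (2Z)-3-iodoprop-2-en-1-yl 2-diazoacetate | [N-]=[N+]=CC(=O)OC/C=C\I
F10 | step 10 | (1S,5R,6S)-6-iodo-3-oxabicyclo[3.1.0]hexan-2-one | O=C1OC[C@@H]2[C@H](I)[C@H]12
F11 | step 10 | 2-[(5R)-5-methyl-5-[(2,4,6-trimethoxyphenyl)methyl]cyclopent-1-en-1-yl]-4,4,5,5-tetramethyl-1,3,2-dioxaborolane | CC1(C)OB(OC1(C)C)C1=CCC[C@]1(C)Cc1c(OC)cc(OC)cc1OC
F12 | step 13 | methyl (1S,2R,3R)-2-[[(1-phenyl-1H-tetrazol-5-yl)sulfanyl]methyl]-3-[(5R)-5-methyl-5-[(2,4,6-trimethoxyphenyl)methyl]cyclopent-1-en-1-yl]cyclopropane-1-carboxylate | COC(=O)[C@@H]1[C@H](CSc2nnnn2-c2ccccc2)[C@@H]1C1=CCC[C@]1(C)Cc1c(OC)cc(OC)cc1OC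
F13 | step 13 | methyl (1S,2R,3R)-2-[[(1-phenyl-1H-tetrazol-5-yl)sulfonyl]methyl]-3-[(5R)-5-methyl-5-[(2,4,6-trimethoxyphenyl)methyl]cyclopent-1-en-1-yl]cyclopropane-1-carboxylate | COC(=O)[C@@H]1[C@H](CS(=O)(=O)c2nnnn2-c2ccccc2)[C@@H]1C1=CCC[C@]1(C)Cc1c(OC)cc(OC)cc1OC
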